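The constants were drawn at random within sensible limits; what happens was integrated by code.

Read late, the chain length in this flask no longer moves with the hour, so the reckoning runs on monomer spent, not on minutes.

free monomer 1.0 M; protic impurity 0.500 M; initiator 2.0 mM; time 5.0 min

- average number of monomer units in a chain (chains begun, living or dead) at 5.0 min
- part of the free monomer that has reacted at 5.0 min

Initiator takes free monomer to start a chain, each living end takes it to lengthen one, and protic impurity takes it to give quenched substrate. Each step is first order in [free monomer], so the steps share one clock, the exposure, which is the time integral of [free monomer]. Each taker exerts a pseudo-first-order pull on free monomer.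

At the start, protic impurity pulls at 0.0200 s⁻¹ and living ends are absent. At exposure 58.8 M·s, [initiator] stands at 36.8% of its charge and [protic impurity] is ten times lower. Living ends then pull at 0.0139 s⁻¹ and protic impurity at 0.00190 s⁻¹, so control has passed to the chains. The joint pull 0.0158 s⁻¹ is weaker than the opening one by a factor of 1.27.

By that exposure, 0.929 M of free monomer is spent. Running the remainder off at that pull gives the final exposure, where spending meets the charge: 63.3 M·s. Monomer not taken by protic impurity, divided by chains begun, gives 409 units per chain. The pull 0.0158 s⁻¹ held across 5.0 min gives 99.1% reacted.

The forecast gives 406 and 99.1%, holding that the “impurity only competes for monomer and never kills living ends”.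

The flask gives 406 and 99.1%.

    free monomer + initiator → living end + monomer in chains (k1 = 0.017 M⁻¹ s⁻¹)
    free monomer + living end → monomer in chains + living end, rate k2*[living end]*[free monomer] (k2 = 11 M⁻¹ s⁻¹)
    protic impurity + free monomer → quenched substrate (k3 = 0.040 M⁻¹ s⁻¹)

Initiator left in the flask at 5.00 min, 34.5% of its charge, reads as exposure 62.7 M·s, beside the reckoned 63.3 M·s. In the neighbour flask, with 0.12 M of protic impurity, the same reckoning finds a joint pull of 0.0144 s⁻¹ at exposure 58.8 M·s and reaches final exposure 87.7 M·s. That reckons 570 units per chain and 1.34% of the charged free monomer left. Its initiator, 23.8% of its charge left at 5.00 min, reads as exposure 84.4 M·s. The neighbour flask gives 572 units per chain and keeps 1.19% of its free monomer.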